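**Retrosynthetic overview**
1. The N–OH is installed last by persilylation and MoO(O2)2·py·HMPA oxidation of the NH-pyridone; just before that, one fluoride step removes two 2-(trimethylsilyl)ethyl ethers and the TBS ether.
2. The C3–acyl bond comes from C3-lithiation of a 2,4-dialkoxypyridine, addition to the decalin aldehyde and oxidation; the C5–carbinol bond comes from a 5-lithiopyridine adding to an epoxy ketone anti to the epoxide.
3. The decalin comes from an intramolecular Diels–Alder reaction of a (2E,8E,10E)-6-methyldodecatrienoate, which forms both carbocycles and four stereocentres under control of the (R)-citronellal methyl group; the triene is made by cross-metathesis, then Wittig olefination.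
4. The epoxy ketone comes from (−)-quinic acid via (S)-4-silyloxycyclohex-2-enone and trans-selective nucleophilic epoxidation.
5. Ring order: cyclohexane (present in quinic acid), epoxide (step 6), pyridine (bought), both decalin rings together (step 11); the fragments are joined in steps 8 and 13.

Assumption: (R)-citronellal of high ee, 5-bromo-2,4-dichloropyridine, (E)-but-2-enyltriphenylphosphonium bromide and MoO(O2)2·py·HMPA are bought; the target is drawn as the 1-hydroxy-2-pyridone tautomer.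

**Epoxy ketone fragment**

Step 1
Reactants: 1 (−)-quinic acid
Product: 2 3,4-O-isopropylidene-1,5-quinide
Conditions: Me2C(OMe)2, TsOH·H2O (cat.), acetone, reflux
Reagents that add atoms: 2,2-dimethoxypropane COC(C)(C)OC
Why: Acid-catalysed transketalisation protects the cis-3,4-diol while the carboxyl lactonises onto the cis C5 hydroxyl; no stereocentre is touched.

Step 2
Reactants: 2 3,4-O-isopropylidene-1,5-quinide
Product: 4 (3R,4S,5R)-5-hydroxy-3,4-(isopropylidenedioxy)cyclohexan-1-one, via triol 3 (not isolated)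
Conditions: NaBH4, EtOH, 0 °C → rt; AcOH, evaporate; then NaIO4, pH 7 phosphate buffer/H2O, 0 °C
Reagents that add atoms: none
Why: Borohydride reduces the lactone to the 1-(hydroxymethyl)-1,5-diol, and periodate glycol cleavage of the tertiary/primary 1,2-diol leaves the C1 ketone with C3–C5 unchanged.

Step 3
Reactants: 4 (3R,4S,5R)-5-hydroxy-3,4-(isopropylidenedioxy)cyclohexan-1-one
Product: 6 (4S,5R)-4,5-(isopropylidenedioxy)cyclohex-2-en-1-one, via mesylate 5 (not isolated)
Conditions: MsCl, Et3N, CH2Cl2, 0 °C → rt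
Reagents that add atoms: none
Why: Mesylation of the β-hydroxy ketone is followed by in situ E1cB elimination, because mesylate leaves far more readily than the acetonide oxygen.

Step 4
Reactants: 6 (4S,5R)-4,5-(isopropylidenedioxy)cyclohex-2-en-1-one
Product: 7 (3R,4S)-3,4-(isopropylidenedioxy)cyclohexan-1-one
Conditions: H2 (1 atm), Pd/C (10 %), EtOAc, rt
Reagents that add atoms: none
Why: Heterogeneous catalytic hydrogenation saturates the enone C=C; both acetonide stereocentres are retained.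

Step 5
Reactants: 7 (3R,4S)-3,4-(isopropylidenedioxy)cyclohexan-1-one
Product: 9 (S)-4-[(tert-butyldimethylsilyl)oxy]cyclohex-2-en-1-one, via hydroxyenone 8 (not isolated)
Conditions: DBU, TBSCl, CH2Cl2, 0 °C → rt
Reagents that add atoms: tert-butyldimethylsilyl chloride CC(C)(C)[Si](C)(C)Cl
Why: DBU-mediated E1cB β-elimination of the C3 acetonide oxygen (acetone is expelled) gives (S)-4-hydroxycyclohexenone, which is silylated in situ; the carbinol centre is quinic acid C4 and is not touched.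

Step 6
Reactants: 9 (S)-4-[(tert-butyldimethylsilyl)oxy]cyclohex-2-en-1-one
Product: 10 (1R,5S,6S)-5-[(tert-butyldimethylsilyl)oxy]-7-oxabicyclo[4.1.0]heptan-2-one
Conditions: 30 % H2O2, benzyltrimethylammonium hydroxide (cat.), THF, 0 °C
Reagents that add atoms: hydrogen peroxide OO
Why: In this Weitz–Scheffer nucleophilic epoxidation the hydroperoxide adds to the β-carbon anti to the adjacent OTBS group, giving the trans-epoxy ketone.

**Pyridine fragment and first union**

Step 7
Reactants: 11 5-bromo-2,4-dichloropyridine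
Product: 12 5-bromo-2,4-bis[2-(trimethylsilyl)ethoxy]pyridine
Conditions: Me3SiCH2CH2OH (2.5 equiv), NaH, DMF, 0 → 80 °C
Reagents that add atoms: 2-(trimethylsilyl)ethanol C[Si](C)(C)CCO
Why: Two-fold SNAr displaces the 4- and 2-chlorides (para and ortho to nitrogen); the 5-bromide, meta to nitrogen, is inert.

Step 8
Reactants: 12 5-bromo-2,4-bis[2-(trimethylsilyl)ethoxy]pyridine; 10 (1R,5S,6S)-5-[(tert-butyldimethylsilyl)oxy]-7-oxabicyclo[4.1.0]heptan-2-one
Product: 14 (1R,2R,5S,6S)-2-{4,6-bis[2-(trimethylsilyl)ethoxy]pyridin-3-yl}-5-[(tert-butyldimethylsilyl)oxy]-7-oxabicyclo[4.1.0]heptan-2-ol, via 5-lithiopyridine 13 (not isolated)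
Conditions: n-BuLi, THF, −78 °C; then 10, −78 °C; sat. aq NH4Cl
Reagents that add atoms: none
Why: Bromine–lithium exchange is followed by 1,2-addition of the aryllithium to the ketone from the face opposite the epoxide oxygen, which sets the tertiary carbinol (2R, OH cis to the epoxide).

**Decalin fragment**

Step 9
Reactants: 15 (R)-citronellal; 16 methyl acrylate
Product: 17 methyl (2E,6R)-6-methyl-8-oxooct-2-enoate
Conditions: second-generation Hoveyda–Grubbs catalyst RuCl2(H2IMes)(=CH–C6H4-2-O-i-Pr) (3 mol %), methyl acrylate (4 equiv), CH2Cl2, 40 °C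
Reagents that add atoms: none
Why: Olefin cross-metathesis of the trisubstituted alkene with the electron-poor acrylate (isobutene is lost) gives the E-enoate; the aldehyde and the methyl stereocentre are spectators.

Step 10
Reactants: 17 methyl (2E,6R)-6-methyl-8-oxooct-2-enoate; 18 (E)-but-2-enyltriphenylphosphonium bromide
Product: 21 methyl (2E,6R,8E,10E)-6-methyldodeca-2,8,10-trienoate, via phosphorus ylide 19 (not isolated), via 8Z-triene 20 (not isolated)
Conditions: 18, NaN(SiMe3)2, THF, −78 °C; then 17, −78 °C → rt; pentane, filter; then I2 (5 mol %), CH2Cl2, hν, rt; aq Na2S2O3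
Reagents that add atoms: none
Why: Wittig olefination with the semi-stabilised allylic ylide gives an 8E/8Z mixture, which iodine-catalysed isomerisation converges on the thermodynamically preferred 8E,10E-diene.

Step 11
Reactants: 21 methyl (2E,6R,8E,10E)-6-methyldodeca-2,8,10-trienoate
Product: 22 methyl (1R,2R,4aS,6R,8aR)-2,6-dimethyl-1,2,4a,5,6,7,8,8a-octahydronaphthalene-1-carboxylate
Conditions: EtAlCl2 (1.0 equiv), CH2Cl2, −20 °C → rt; 1 M HCl
Reagents that add atoms: none
Why: The Lewis-acid-promoted intramolecular Diels–Alder reaction proceeds through the ester-endo, chair-like transition state with the C6 methyl equatorial, forming both rings and setting C1, C2, C4a and C8a (trans ring fusion, ester cis to the C2 methyl).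

Step 12
Reactants: 22 methyl (1R,2R,4aS,6R,8aR)-2,6-dimethyl-1,2,4a,5,6,7,8,8a-octahydronaphthalene-1-carboxylate
Product: 23 (1R,2R,4aS,6R,8aR)-2,6-dimethyl-1,2,4a,5,6,7,8,8a-octahydronaphthalene-1-carbaldehyde
Conditions: i-Bu2AlH (1.1 equiv), CH2Cl2, −78 °C; MeOH, then aq KNaC4H4O6
Reagents that add atoms: none
Why: In this partial hydride reduction the aluminium hemiacetal survives at −78 °C and collapses to the aldehyde on work-up; C1 keeps its equatorial, thermodynamically favoured configuration.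

**Assembly and end game**

Step 13
Reactants: 14 (1R,2R,5S,6S)-2-{4,6-bis[2-(trimethylsilyl)ethoxy]pyridin-3-yl}-5-[(tert-butyldimethylsilyl)oxy]-7-oxabicyclo[4.1.0]heptan-2-ol; 23 (1R,2R,4aS,6R,8aR)-2,6-dimethyl-1,2,4a,5,6,7,8,8a-octahydronaphthalene-1-carbaldehyde
Product: 25 [(1R,2R,4aS,6R,8aR)-2,6-dimethyl-1,2,4a,5,6,7,8,8a-octahydronaphthalen-1-yl]{5-[(1R,2R,5S,6S)-5-(tert-butyldimethylsilyloxy)-2-hydroxy-7-oxabicyclo[4.1.0]heptan-2-yl]-2,4-bis[2-(trimethylsilyl)ethoxy]pyridin-3-yl}methanol (carbinol epimers), via dilithio species 24 (not isolated)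
Conditions: n-BuLi (2.2 equiv), THF, −78 → −20 °C; recool to −78 °C, then 23; sat. aq NH4Cl
Reagents that add atoms: none
Why: After deprotonation of the OH, directed ortho-lithiation occurs at the C–H flanked by the two ether oxygens and the aryllithium adds 1,2 to the aldehyde; the new carbinol centre forms as a mixture, which does not matter because it is oxidised next.

Step 14
Reactants: 25 the carbinol epimers from step 13
Product: 26 [(1R,2R,4aS,6R,8aR)-2,6-dimethyl-1,2,4a,5,6,7,8,8a-octahydronaphthalen-1-yl]{5-[(1R,2R,5S,6S)-5-(tert-butyldimethylsilyloxy)-2-hydroxy-7-oxabicyclo[4.1.0]heptan-2-yl]-2,4-bis[2-(trimethylsilyl)ethoxy]pyridin-3-yl}methanone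
Conditions: Dess–Martin periodinane, pyridine, CH2Cl2, 0 °C → rt
Reagents that add atoms: none
Why: Dess–Martin oxidation converts the secondary pyridyl carbinol to the ketone; the tertiary alcohol, epoxide, alkene and silyl groups are inert.

Step 15
Reactants: 26 the pyridyl ketone from step 14
Product: 27 3-[(1R,2R,4aS,6R,8aR)-2,6-dimethyl-1,2,4a,5,6,7,8,8a-octahydronaphthalene-1-carbonyl]-5-[(1R,2R,5S,6R)-2,5-dihydroxy-7-oxabicyclo[4.1.0]heptan-2-yl]-4-hydroxypyridin-2(1H)-one
Conditions: Bu4NF (6 equiv), AcOH (3 equiv), THF, 0 °C → rt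
Reagents that add atoms: none
Why: Fluoride attack at silicon triggers β-elimination (ethene and Me3SiF) that frees both pyridine oxygens and also cleaves the TBS ether; AcOH buffering suppresses alkoxide-driven epoxide migration.

Step 16
Reactants: 27 the NH-pyridone from step 15
Product: 30 3-[(1R,2R,4aS,6R,8aR)-2,6-dimethyl-1,2,4a,5,6,7,8,8a-octahydronaphthalene-1-carbonyl]-5-[(1R,2R,5S,6R)-2,5-dihydroxy-7-oxabicyclo[4.1.0]heptan-2-yl]-1,4-dihydroxypyridin-2(1H)-one, via persilylated pyridine 28 (not isolated), via silylated N-oxide 29 (not isolated)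
Conditions: N,O-bis(trimethylsilyl)acetamide (6 equiv), Me3SiCl (cat.), CH2Cl2, rt; then MoO(O2)2·py·HMPA (1.5 equiv), CH2Cl2, rt, dark; aq Na4EDTA, then citric acid to pH 4
Reagents that add atoms: oxodiperoxomolybdenum–pyridine–HMPA complex O=[Mo]12(OO1)OO2.c1ccncc1.CN(C)P(=O)(N(C)C)N(C)C
Why: In this Sammes-type hydroxamic acid synthesis the nitrogen of the 2-(trimethylsilyloxy)pyridine is oxidised by the peroxomolybdenum complex (which, with pyridine bound, does not epoxidise the isolated ring alkene), and hydrolysis of the silyl groups gives the 1-hydroxy-2-pyridone.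

**Compound list**

1 | (−)-quinic acid, (1S,3R,4S,5R)-1,3,4,5-tetrahydroxycyclohexane-1-carboxylic acid | C1[C@H]([C@H]([C@@H](C[C@@]1(C(=O)O)O)O)O)O | starting material
2 | 3,4-O-isopropylidene-1,5-quinide (1,5-lactone of quinic acid, cis-3,4-diol as acetonide) | O[C@@]12C[C@H]3OC(C)(C)O[C@H]3[C@@H](C1)OC2=O | intermediate
3 | 1-(hydroxymethyl)-3,4-(isopropylidenedioxy)cyclohexane-1,5-diol (quinic acid numbering, configuration as in 2) | OC[C@]1(O)C[C@H]2OC(C)(C)O[C@H]2[C@H](O)C1 | intermediate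
4 | (3R,4S,5R)-5-hydroxy-3,4-(isopropylidenedioxy)cyclohexan-1-one | O=C1C[C@H]2OC(C)(C)O[C@H]2[C@H](O)C1 | intermediate
5 | 5-O-methanesulfonate of 4 | O=C1C[C@H]2OC(C)(C)O[C@H]2[C@H](OS(C)(=O)=O)C1 | intermediate
6 | (4S,5R)-4,5-(isopropylidenedioxy)cyclohex-2-en-1-one | O=C1C[C@H]2OC(C)(C)O[C@H]2C=C1 | intermediate
7 | (3R,4S)-3,4-(isopropylidenedioxy)cyclohexan-1-one | O=C1C[C@H]2OC(C)(C)O[C@H]2CC1 | intermediate
8 | (S)-4-hydroxycyclohex-2-en-1-one | O=C1C=C[C@@H](O)CC1 | intermediate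
9 | (S)-4-[(tert-butyldimethylsilyl)oxy]cyclohex-2-en-1-one | O=C1C=C[C@@H](O[Si](C)(C)C(C)(C)C)CC1 | intermediate
10 | (1R,5S,6S)-5-[(tert-butyldimethylsilyl)oxy]-7-oxabicyclo[4.1.0]heptan-2-one (epoxide trans to OTBS) | O=C1CC[C@H](O[Si](C)(C)C(C)(C)C)[C@H]2O[C@@H]12 | intermediate
11 | 5-bromo-2,4-dichloropyridine | Clc1cc(Cl)c(Br)cn1 | starting material
12 | 5-bromo-2,4-bis[2-(trimethylsilyl)ethoxy]pyridine | C[Si](C)(C)CCOc1cc(OCC[Si](C)(C)C)c(Br)cn1 | intermediate
13 | 5-lithio-2,4-bis[2-(trimethylsilyl)ethoxy]pyridine | [Li]c1cnc(OCC[Si](C)(C)C)cc1OCC[Si](C)(C)C | intermediate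
14 | (1R,2R,5S,6S)-2-{4,6-bis[2-(trimethylsilyl)ethoxy]pyridin-3-yl}-5-[(tert-butyldimethylsilyl)oxy]-7-oxabicyclo[4.1.0]heptan-2-ol (aryl trans to the epoxide, cis to OTBS) | C[Si](C)(C)CCOc1cc(OCC[Si](C)(C)C)c(cn1)[C@]1(O)CC[C@H](O[Si](C)(C)C(C)(C)C)[C@H]2O[C@H]21 | intermediate
15 | (R)-citronellal, (3R)-3,7-dimethyloct-6-enal | C[C@H](CCC=C(C)C)CC=O | starting material
16 | methyl acrylate | C=CC(=O)OC | starting material
17 | methyl (2E,6R)-6-methyl-8-oxooct-2-enoate | COC(=O)/C=C/CC[C@@H](C)CC=O | intermediate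
18 | (E)-but-2-enyltriphenylphosphonium bromide | C/C=C/C[P+](c1ccccc1)(c1ccccc1)c1ccccc1.[Br-] | starting material
19 | (E)-but-2-enylidenetriphenylphosphorane | C/C=C/C=P(c1ccccc1)(c1ccccc1)c1ccccc1 | intermediate
20 | methyl (2E,6R,8Z,10E)-6-methyldodeca-2,8,10-trienoate | COC(=O)/C=C/CC[C@@H](C)C/C=C\C=C\C | intermediate
21 | methyl (2E,6R,8E,10E)-6-methyldodeca-2,8,10-trienoate | COC(=O)/C=C/CC[C@@H](C)C/C=C/C=C/C | intermediate
22 | methyl (1R,2R,4aS,6R,8aR)-2,6-dimethyl-1,2,4a,5,6,7,8,8a-octahydronaphthalene-1-carboxylate (trans-fused) | C[C@@H]1CC[C@H]2[C@H](C(=O)OC)[C@H](C)C=C[C@@H]2C1 | intermediate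
23 | (1R,2R,4aS,6R,8aR)-2,6-dimethyl-1,2,4a,5,6,7,8,8a-octahydronaphthalene-1-carbaldehyde | C[C@@H]1CC[C@H]2[C@H](C=O)[C@H](C)C=C[C@@H]2C1 | intermediate
24 | C3-lithiated lithium alkoxide of 14 | [Li]c1c(OCC[Si](C)(C)C)ncc(c1OCC[Si](C)(C)C)[C@]1(O[Li])CC[C@H](O[Si](C)(C)C(C)(C)C)[C@H]2O[C@H]21 | intermediate
25 | pyridyl(decalinyl)methanol from 14 and 23, epimers at the carbinol carbon | C[C@@H]1CC[C@H]2[C@H](C(O)c3c(OCC[Si](C)(C)C)ncc([C@]4(O)CC[C@H](O[Si](C)(C)C(C)(C)C)[C@H]5O[C@H]54)c3OCC[Si](C)(C)C)[C@H](C)C=C[C@@H]2C1 | intermediate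
26 | corresponding pyridyl decalinyl ketone | C[C@@H]1CC[C@H]2[C@H](C(=O)c3c(OCC[Si](C)(C)C)ncc([C@]4(O)CC[C@H](O[Si](C)(C)C(C)(C)C)[C@H]5O[C@H]54)c3OCC[Si](C)(C)C)[C@H](C)C=C[C@@H]2C1 | intermediate
27 | 3-acyl-4-hydroxy-5-(epoxydihydroxycyclohexyl)pyridin-2(1H)-one (N–H analogue of the target) | C[C@@H]1CC[C@H]2[C@H](C(=O)c3c(O)c([C@]4(O)CC[C@H](O)[C@H]5O[C@H]54)c[nH]c3=O)[C@H](C)C=C[C@@H]2C1 | intermediate
28 | tetrakis(trimethylsilyl) derivative of 27 (2,4-bis(silyloxy)pyridine, both side-chain OH silylated) | C[C@@H]1CC[C@H]2[C@H](C(=O)c3c(O[Si](C)(C)C)ncc([C@]4(O[Si](C)(C)C)CC[C@H](O[Si](C)(C)C)[C@H]5O[C@H]54)c3O[Si](C)(C)C)[C@H](C)C=C[C@@H]2C1 | intermediate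
29 | pyridine N-oxide of 28 | C[C@@H]1CC[C@H]2[C@H](C(=O)c3c(O[Si](C)(C)C)[n+]([O-])cc([C@]4(O[Si](C)(C)C)CC[C@H](O[Si](C)(C)C)[C@H]5O[C@H]54)c3O[Si](C)(C)C)[C@H](C)C=C[C@@H]2C1 | intermediate
30 | 3-[(1R,2R,4aS,6R,8aR)-2,6-dimethyl-1,2,4a,5,6,7,8,8a-octahydronaphthalene-1-carbonyl]-5-[(1R,2R,5S,6R)-2,5-dihydroxy-7-oxabicyclo[4.1.0]heptan-2-yl]-1,4-dihydroxypyridin-2(1H)-one | C[C@@H]1CC[C@H]2[C@H](C(=O)c3c(O)c([C@]4(O)CC[C@H](O)[C@H]5O[C@H]54)cn(O)c3=O)[C@H](C)C=C[C@@H]2C1 | target

**Step count**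

Total: 16 steps. Longest linear sequence: 11 steps (1–6, 8, 13–16, from quinic acid).

**Three steps most likely to fail, each with a fallback**

Step 16 (late N-hydroxylation; modest yields are typical and the substrate carries an alkene and four hydroxyl groups). The fallback puts the N–O bond in before the alkene-bearing decalin arrives. It sets out from 14 and returns at 30. Compound 14 is brominated with NBS in MeCN at the pyridine carbon between the two ether oxygens to give the bromopyridine F1. Its nitrogen is oxidised with mCPBA (CH2Cl2, rt) to the pyridine N-oxide F2. Bromine–magnesium exchange with i-PrMgCl·LiCl (2.2 equiv, THF, −40 °C) and addition of aldehyde 23 gives the carbinol N-oxide F3. Dess–Martin oxidation gives the ketone N-oxide F4. Bu4NF/AcOH then removes both 2-(trimethylsilyl)ethyl groups and the TBS ether; loss of the 2-O-alkyl group from an N-oxide gives the 1-hydroxy-2-pyridone directly, which is 30.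

Step 13 (directed lithiation of a substrate carrying a lithium alkoxide and an epoxide, then addition to a hindered aldehyde). The fallback replaces deprotonation by halogen–metal exchange. It sets out from 14 and returns at 25. Compound 14 is iodinated with N-iodosuccinimide (MeCN, rt) at the same ring carbon to give the iodopyridine F5. Iodine–magnesium exchange with i-PrMgCl·LiCl (2.2 equiv, THF, −40 °C) gives the arylmagnesium reagent regiospecifically, and it adds to 23 to give 25.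

Step 11 (endo/exo and facial selectivity rest only on the remote methyl group and a modestly activated ester). The fallback switches to the more reactive enal dienophile so that the cycloaddition runs at −78 °C. It sets out from 21 and returns at 23, bypassing 22. Ester 21 is reduced with i-Bu2AlH (2.2 equiv, −78 → 0 °C) to the trienol F6, which is oxidised with MnO2 (CH2Cl2, rt) to the trienal F7. Me2AlCl (CH2Cl2, −78 °C) then promotes the intramolecular Diels–Alder reaction through the same aldehyde-endo, methyl-equatorial transition state and gives aldehyde 23 directly.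

**Further compounds**

F1 | step 16 | (1R,2R,5S,6S)-2-{5-bromo-4,6-bis[2-(trimethylsilyl)ethoxy]pyridin-3-yl}-5-[(tert-butyldimethylsilyl)oxy]-7-oxabicyclo[4.1.0]heptan-2-ol | C[Si](C)(C)CCOc1ncc(c(OCC[Si](C)(C)C)c1Br)[C@]1(O)CC[C@H](O[Si](C)(C)C(C)(C)C)[C@H]2O[C@H]21
F2 | step 16 | pyridine N-oxide of F1 | C[Si](C)(C)CCOc1c(Br)c(OCC[Si](C)(C)C)c(c[n+]1[O-])[C@]1(O)CC[C@H](O[Si](C)(C)C(C)(C)C)[C@H]2O[C@H]21
F3 | step 16 | pyridine N-oxide of carbinol 25 (carbinol epimers) | C[C@@H]1CC[C@H]2[C@H](C(O)c3c(OCC[Si](C)(C)C)[n+]([O-])cc([C@]4(O)CC[C@H](O[Si](C)(C)C(C)(C)C)[C@H]5O[C@H]54)c3OCC[Si](C)(C)C)[C@H](C)C=C[C@@H]2C1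
F4 | step 16 | pyridine N-oxide of ketone 26 | C[C@@H]1CC[C@H]2[C@H](C(=O)c3c(OCC[Si](C)(C)C)[n+]([O-])cc([C@]4(O)CC[C@H](O[Si](C)(C)C(C)(C)C)[C@H]5O[C@H]54)c3OCC[Si](C)(C)C)[C@H](C)C=C[C@@H]2C1
F5 | step 13 | (1R,2R,5S,6S)-2-{5-iodo-4,6-bis[2-(trimethylsilyl)ethoxy]pyridin-3-yl}-5-[(tert-butyldimethylsilyl)oxy]-7-oxabicyclo[4.1.0]heptan-2-ol | C[Si](C)(C)CCOc1ncc(c(OCC[Si](C)(C)C)c1I)[C@]1(O)CC[C@H](O[Si](C)(C)C(C)(C)C)[C@H]2O[C@H]21
F6 | step 11 | (2E,6R,8E,10E)-6-methyldodeca-2,8,10-trien-1-ol | OC/C=C/CC[C@@H](C)C/C=C/C=C/C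
F7 | step 11 | (2E,6R,8E,10E)-6-methyldodeca-2,8,10-trienal | O=C/C=C/CC[C@@H](C)C/C=C/C=C/C
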